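The data come from a simulation with constants of no real substance; scatter was added.

What I count in this flask is a leftover: how many e-foldings the unreacted starting material has passed through, the natural logarithm of its charge over what remains.

| setting | spring | summer | autumn | flask |
|---|---|---|---|---|
| starting material | 10 mM | 10 mM | 5 mM | 10 mM |
| coupling partner | 18 mM | 18 mM | 18 mM | 18.0 mM |
| initiator | 1 mM | 2.2 mM | 1.5 mM | 1.5 mM |
| remark | run made earlier | run made earlier | run made earlier |  |
| time |  |  |  | 40 min |

- spring (time / min: product / %, crystals / %): 3.00: 2.5, 0; 8.00: 10.9, 2.1; 15.0: 19.8, 0; 25.0: 31.3, 0.6; 30.0: 34.7, 5.6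
- summer (time / min: product / %, crystals / %): 3.00: 6.4, 0; 8.00: 16.8, 0; 15.0: 29.4, 0.8; 25.0: 42.9, 14.3; 30.0: 49.8, 18.7
- autumn (time / min: product / %, crystals / %): 3.00: 6.1, 0.6; 8.00: 16.0, 2.3; 15.0: 27.4, 2.8; 25.0: 40.0, 0.1; 30.0: 46.3, 0

(scatter of a reading: 1 percentage point)

- product is meant together with its crystals
- solid, in amounts per volume of the solution: crystals
- what was read earlier has a scatter of 1 percentage point, one standard deviation

- product and crystals together at 40 min, in percent of the starting material charged
- concentration of product in solution at 40 min, in percent of saturation

Does this count grow evenly with time? In the spring run it stands at 0.426 after 30.0 min, twice its value after 15.0 min, so I read the leftover as a pseudo-first-order decay.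

How does the count depend on initiator? The summer run reaches 0.689 after 30.0 min, and the two runs together read as an order of 0.610 in initiator. The flask has the same charges of starting material and coupling partner as these two runs, so I scale spring by initiator and time. This gives the flask a turnover count n of 0.728, which means 51.7% reacted, or 5.17 mM of c(product) in all forms.

Does the flask crystallise? Dissolved product beside crystals reads 2.91 mM in spring and 3.11 mM in summer, and my total is more than either. I therefore expect crystals, and a solution near those readings.

The forecast gives 52% (49% to 55%) and 104% of saturation (98% to 115%): “so the flask should be crystallised and just above saturation”.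

The flask gives 52.7% and 103% of saturation.

    initiator → 2 initiating radical (k = 7.90 × 10⁻⁵ s⁻¹)
    starting material + initiating radical → capped initiator + first chain carrier (k = 1.20 × 10⁵ L mol⁻¹ s⁻¹)
    coupling partner + first chain carrier → product + second chain carrier (k = 3600 L mol⁻¹ s⁻¹)
    starting material + second chain carrier → released group + first chain carrier (k = 5400 L mol⁻¹ s⁻¹)
    2 second chain carrier → ended chains (k = 4.00 × 10⁷ L mol⁻¹ s⁻¹)
    crystals ⇌ product, rate k6*(cs6 - [product]) while solid is left; crystals form when [product] > cs6 (solubility = 2.90 mM, k = 0.0160 s⁻¹)

A neighbouring flask differs in one setting, 4.5 mM of coupling partner. With n at 0.728, the count asks for 5.17 mM of product, but each product takes one coupling partner and the charge is smaller. The coupling partner is the limiting reagent there, with a cap of 45.0%. That neighbour gives 45.0%, with 0% of its coupling partner left. Its starting material stands at 54%, a count of 0.616.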